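The runs stem from a simulated flask with constants of no real substance; noise was put on by code.

Per day, the spring run lost 0.116 d⁻¹ of its unreacted substrate up to 5.00 d, but only 0.0243 d⁻¹ between 15.0 d and 20.0 d. This is a pseudo-first-order rate, counted on both substrates, because left-handed product passes half of the two together and the right-handed substrate must feed in. The midnight run reads much the same.

| setting | spring | midnight | flask |
|---|---|---|---|
| left-handed substrate | 10 mM | 15 mM | 20 mM |
| right-handed substrate | 10 mM | 15 mM | 20 mM |
| coupling partner | 60 mM | 60 mM | 60.0 mM |
| free catalyst | 0.50 mM | 0.50 mM | 0.50 mM |
| remark | run made earlier | run made earlier |  |

| run | time / d | left-handed product / % | left-handed substrate / % |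
|---|---|---|---|
| spring | 5.00 | 44 | 29 |
| spring | 10.0 | 60 | 20 |
| spring | 15.0 | 65 | 16 |
| spring | 20.0 | 69 | 13 |
| midnight | 5.00 | 45 | 29 |
| midnight | 10.0 | 58 | 21 |
| midnight | 15.0 | 65 | 14 |
| midnight | 20.0 | 69 | 16 |

(readings scatter by 1.5 percentage points)

- free catalyst is single-handed; left-handed substrate and right-handed substrate are mirror images of each other, charged as a racemate, each of them at the stated concentration
- no earlier run changes the charge of free catalyst; that part of a forecast is a guess
- no earlier run changes the charge of coupling partner; that part of a forecast is a guess

- apparent order in coupling partner when 50% of the left-handed substrate and right-handed substrate together are converted (percent change of the rate of making left-handed product for one percent more coupling partner charged)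
- factor on the rate of making left-handed product when 50% of the left-handed substrate and right-handed substrate together are converted if free catalyst is charged twice over

That rate fell by a factor of 4.77. In the spring run, the fall of coupling partner gives at most 1.30 of this, so I give the remaining 3.68 to fading catalyst, at about 0.0868 d⁻¹.

I reckon with a budget: the natural log of charged over unreacted substrate that a charge of catalyst can pay for. As a first answer, take the stall as the end:

first round: 1.17

Then add what the late rate still pays while it fades:

second round: 1.39

This conversion budget leaves 24.9% of the substrate unreacted at the end. My guess, which no run tests, is that coupling partner speeds coupling and catalyst loss alike, so that catalyst spent follows conversion, not time. Half conversion then costs 49.9% of the catalyst. A doubled charge spends the same amount, which gives a factor of 3.00. The order is charged over remaining coupling partner, 1.50.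

The forecast gives 2.4 and 2.3, and of its two explanations says: “I hedge between the two”.

The flask gives an order of 1.5 and a factor of 2.84.

    left-handed substrate ⇌ right-handed substrate (k = 0.00150 min⁻¹)
    coupling partner + free catalyst → spent catalyst (k = 0.00140 M⁻¹ min⁻¹)
    coupling partner + free catalyst + right-handed substrate → free catalyst + right-handed product (k = 0.0800 M⁻² min⁻¹)
    coupling partner + free catalyst + left-handed substrate → free catalyst + left-handed product (k = 8.10 M⁻² min⁻¹)

At 3.52 d in this flask, coupling uses coupling partner 73 times as fast as catalyst loss does. Spending the budget of 1.39 in full leaves 24.9% of the substrate by my reckoning, and at 250 d, with free catalyst at 0%, the flask holds 11.9% left-handed and 11.9% right-handed substrate.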